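**The vessel.** A closed, stirred vessel at constant volume and temperature holds starting material, which the enzyme turns into target. The ochre run shows the first 80.0 s of this, and its percentages drift below 100, so target is being lost as well as made.

| flask | starting material | enzyme | remark | time |
|---|---|---|---|---|
| ochre | 0.070 M | 14 µM | run made earlier |  |
| flask | 0.14 M | 14 µM |  | 12 min |

ochre run (percent of the starting material charged)

| time / s | target / % | starting material / % |
|---|---|---|
| 12.0 | 3.2 | 98.0 |
| 25.0 | 6.0 | 93.9 |
| 40.0 | 8.6 | 91.1 |
| 50.0 | 11.1 | 87.6 |
| 60.0 | 12.6 | 86.3 |
| 80.0 | 15.2 | 82.5 |

(each reading ± 0.5 percentage points)

1. when, up to 12 min, the flask holds most target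
2. the amount of target, in percent of the starting material charged, at that time
3. earliest time at which at least nineteen twentieths of that best amount are there, in min
4. latest time at which they still are, in min



**Way one.** Read the bend of the ochre target curve. If target climbs toward a level, equal time steps close equal shares of the gap. The reading at 80.0 s over the one at 40.0 s is 1.77. That gives a closing constant of 0.397 min⁻¹ and an ochre level of 37.0%. Their product, 0.147 min⁻¹ of the charge, is the early making. The early fall of starting material, from other readings, gives 0.146 min⁻¹, and the two match.

**Way two.** Use the balance instead. The ochre readings at 80.0 s miss 2.30% of the charge. Over the triangle under the target curve, that gives a loss constant of 0.227 min⁻¹, lower than way one's, and a level of 64.3%.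

**The cheat.** Way two holds making at its early pace. Yet ochre starting material falls at 0.102 min⁻¹ between 50.0 s and 80.0 s, slower than at the start. The bend registers that slowing too, so you keep way one, though a scatter of 0.5 percentage points leaves it loose.

**The bet.** Suppose the enzyme works flat out, zero-order in starting material; ochre is a single charge and does not test this. Making per charge then drops to half in the flask, while the closing constant stays. The flask's ceiling, the share of the charge at which target is lost as fast as it is made (a quasi-steady-state level), is 18.5%.

**The forecast.** The forecast differs from this ceiling, giving 33% at 7 min and a window from 5 min to 9.5 min, and it reasons: “The peak yield depends only on selectivity, so it stays put.”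

**The flask.** The flask peaks at 7.57 min with 17.0%, below the ceiling of 18.5%. Its window runs from 4.99 min to 11.1 min.

    starting material + enzyme → target + enzyme, rate k1*[starting material]*[enzyme]/(1 + ([starting material]/Km1) + ([target]/Kp1)) (4.60 mM, 2.60 mM, k = 3.10 × 10⁵ M⁻¹ min⁻¹)
    target → over-reaction product (k = 0.300 min⁻¹)
    2 enzyme ⇌ resting dimer, settled at all times (K = 44000 M⁻¹)

**The neighbour.** The neighbour flask, stopped at 3.0 min, tests the climb. The ceiling of 18.5%, times the share of the gap closed by then, gives 12.9%. That neighbour reached 13.5% of target, with 79.2% starting material remaining.

All runs come from a simulation with constants of no real substance; noise was put on by code.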